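Atom labels used throughout: the furofuran is numbered as 3,7-dioxabicyclo[3.3.0]octane (C1 and C5 at the ring fusion, C2 carrying guaiacyl ring A, O3–C4 and O7–C8 as the two OCH2 arms, C6 carrying ring B). The dihydrobenzofuran is primed (O1', C2' carrying guaiacyl ring C, C3' carrying CH2OH, C5' bonded to C6, C7' carrying OMe).

## The problem

The target 19 is a sesquilignan: a cis-fused furofuran carries ring A at C2 and, at C6, the arene (ring B) of a 7'-methoxy-2',3'-dihydrobenzofuran that bears ring C at C2' and CH2OH at C3'. It has six stereocentres in two clusters: C1, C2, C5 and C6 (all S) and C2', C3' (both S). Reading the configuration shows that both aryl groups of the bicycle sit on its concave face (endo,endo) and that ring C and CH2OH are cis on the five-membered ring. Both clusters are therefore in the less stable arrangement and must be made and kept under kinetic control. Inside the furofuran, C1 and C2 can direct C5 and C6 because only a cis ring fusion is possible. The flat ring B insulates the two clusters from each other, so absolute configuration has to be brought in twice. The bonds C2–O3, C6–O7 and C2'–O1' are benzylic and para to an oxygen donor. Acids ionise them with drift to the exo or trans isomers, hydrogenolysis cleaves them, and free phenols make both worse. C3' is also epimerisable for as long as it carries a carbonyl group. The enabling feature is C6: it is bonded to O7, C5, ring B and hydrogen, so it is the aldehyde carbon of ring B placed between a hydroxyl oxygen (O7 on C8) and a carbon nucleophile (C5). If C4 is raised to the acetal level, C5 is the β-carbon of the enol ether O3–C4=C5 of a 2-aryl-2,3-dihydrofuran-3-methanol, and the second oxolane can be closed through an aryl oxocarbenium ion.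

## Retrosynthesis

**19 ⇒ 18 ⇒ 17 (C4–H and the O–acyl bonds).** The last operations are chosen to be non-acidic and non-hydrogenolytic. In 18 the C3' substituent is still a methyl ester and ring A and ring C are pivalates, so one hydride treatment gives the CH2OH and both phenols of 19. Compound 18 is traced to the C4 methyl acetal 17, which is reduced to CH2 by ionic hydrogenation. The acetal is not an extra burden: it is the oxidation level at which C5 is nucleophilic. The forward steps must leave the three benzylic C–O bonds and C3' untouched, which is why ring A and ring C are acylated and C3' keeps an electron-withdrawing ester until the end.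

**17 ⇒ 8 + 15 (O7–C6, C5–C6 and C4–OMe).** Cutting both bonds at C6 divides the molecule into the dihydrofuran alcohol 8 (ring A, C1, C2, O3, C4, C5, C8, O7) and the aldehyde acetal 15 (C6, ring B, the dihydrobenzofuran and ring C). The mirror-image cut at C2 would put the large benzofuran on the dihydrofuran and would force its synthesis through a pyrolysis on a heavy, enantiopure aldehyde. The chosen orientation keeps the dihydrofuran small and uses the complex half only as an electrophile. The union is fully convergent and forms one ring, two skeletal bonds and three stereocentres. It must proceed by acetal exchange before any carbon–carbon bond forms (mixed acetal 16) and must close under kinetic control, so that ring B ends on the concave face.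

**15 ⇒ 14 ⇒ 13 ⇒ 12 (C2'–C3', then N2, then aryl–CH2).** The cis-dihydrobenzofuran is opened at C2'–C3' to the aryldiazoacetate 14, because carbenoid insertion into the O–CH2–aryl bond gives the cis isomer kinetically and a chiral dirhodium carboxylate sets both centres at once. Ring closure by C–O bond formation at C2' would pass through a benzylic cation and favour trans. Compound 14 comes from the arylacetate 13 by diazo transfer, and 13 from the aryl bromide 12 by palladium-catalysed coupling with a zinc ester enolate. The aldehyde is masked as the dimethyl acetal from 12 onwards, which is the form the key step needs.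

**12 ⇒ 11 ⇒ 9 + 10 (acetal C–O, then O–CH2).** Bromide 12 is the acetal of aldehyde 11, an aryl benzyl ether assembled from the benzylic alcohol 9 and 5-bromovanillin 10. In 10 the bromine, hydroxyl, methoxy and formyl groups already stand where C3a', O1', the 7'-OMe and C6 are needed, so ring B needs no further functionalisation.

**8 ⇒ 7 ⇒ 6 ⇒ 5 ⇒ 4 ⇒ 2 + 3 (resolution, O–acyl, ester reduction, C2–C3 of the dihydrofuran, epoxide).** Alcohol 8 is the (2S,3S)-enantiomer of racemic 7, obtained by kinetic resolution. Compound 7 is the phenol pivalate of diol 6, which arises from ester 5 by hydride reduction; the reduction also removes the first pivalate, and this is accepted. The cis-dihydrofuran 5 is the electrocyclisation product of the carbonyl ylide from vinyl epoxide 4. Compound 4 is the vinylogous Darzens product of aldehyde 2 and bromocrotonate 3. This sequence is preferred to open-chain aldol routes because the electrocyclisation gives the 2,3-cis relationship directly and in few steps.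

**2 ⇐ 1 and 9 ⇐ 2.** Both guaiacyl rings come from vanillin 1 through its pivalate 2, which supplies ring A directly and ring C after reduction to 9.

## Roads not taken

**Alternative 1: tandem conjugate addition–aldol on a chiral butenolide.**
- Cut: C5–C6 and C1–C2, leaving C1, C5, C4 and C8 as a lactone.
- Forward key step: the lithiated dithiane A3 of the benzofuran aldehyde adds to the β-carbon of the menthyloxy butenolide A2 anti to the auxiliary. The enolate is trapped by the ring A aldehyde to give the trans,trans lactone A1.
- Merits: three components are joined in one flask, and C1 and C5 are set absolutely by a cheap auxiliary with no resolution.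
- Weak points: in A1, C6 is still a dithiane carbon and C2 a free carbinol, so the two benzylic centres that define the endo,endo array are not set. They would be made later by two ring closures at para-oxygenated benzylic carbinols. These closures run through benzylic cations and favour the exo isomers, and two clean SN2 closures with inversion cannot be relied on there. Dithiane removal, ketone reduction, lactone and acetal reduction and two cyclisations add at least five steps after A1.
- Comparison: this road is better for the absolute configuration of the ring fusion, where the chosen plan discards half of 7 in a resolution. The chosen plan sets against it that the endo,endo array is formed kinetically in one step, with only two steps after it.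

**Alternative 2: late carbenoid C–H insertion.**
- Cut: C2'–C3' as the last skeletal bond.
- Forward key step: the aryldiazoacetate A5, which already contains the complete endo,endo furofuran, is decomposed by a chiral dirhodium carboxylate. The carbenoid inserts into the O–CH2–aryl C–H bond to give the cis ester A4.
- Merits: cis is the inherent outcome, and the acid-sensitive cis-dihydrobenzofuran is formed only after all Lewis-acid steps. This is a real advantage over the chosen plan.
- Weak points: the arylacetate, the diazo group and the insertion must all be installed on the most valuable intermediate, giving at least five linear steps after the furofuran is made. A5 offers four ether oxygens and further benzylic ether C–H bonds to the carbenoid. Any shortfall in catalyst control appears as a diastereomer of a large molecule.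
- Comparison: the chosen plan answers the acid sensitivity by keeping C3' as an ester and ring C as a pivalate, which disfavour ionisation at C2'. It performs the insertion on a small molecule whose enantiomeric purity can be checked, and it stays convergent.

**Alternative 3: pyrone–alkyne Diels–Alder.**
- Cut: two bonds of ring B (C7a'–C3a' and C5'–C4').
- Forward key step: heating the 3-alkoxy-2-pyrone A7, which carries a tethered terminal alkyne, gives an intramolecular cycloaddition. Loss of CO2 then gives the dihydrobenzofuran A6.
- Merits: no diazo compound, no rhodium and no epimerisable ester at C3'. The tether fixes the regiochemistry, and C2'/C3' are set before the ring exists.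
- Weak points: the stereodiad needs its own asymmetric open-chain synthesis. Joining the para-oxygenated benzylic carbon C2' to the pyrone oxygen without loss of configuration is doubtful. The electron-rich pyrone and the unactivated alkyne call for high temperature, at which a benzylic pyronyl ether may fragment. A6 still needs deacylation, oxidation to the aldehyde and acetalisation before the furofuran can be addressed.
- Comparison: this road is better in avoiding the C3' epimerisation risk that 15, 17 and 18 carry. It is longer, less precedented and solves only the fragment. The chosen plan relies on low-temperature hydride reduction of cis esters, a known and stereoretentive operation.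

Key step: step 13

## Route

Assumption 1: the lipase is taken to acylate the (2R,3R)-enantiomer of 7 faster, so that the (2S,3S)-alcohol 8 remains unreacted.
Assumption 2: the (R)-configured catalyst Rh2(R-PTTL)4 is taken to give the (2S,3R)-ester 15; if the sense proves opposite, its mirror image Rh2(S-PTTL)4 is used.

Step 1
Reactants: 1 vanillin
Product: 2 4-formyl-2-methoxyphenyl pivalate
Conditions: PivCl, Et3N, DMAP (cat.), CH2Cl2, 0 °C → rt
Reagents that add atoms: pivaloyl chloride, CC(C)(C)C(Cl)=O
Why: O-acylation of the phenol (nucleophilic acyl substitution); the hindered, non-enolisable pivalate should tolerate the amide base of step 2 and the pyrolysis of step 3, and the same compound serves ring A and ring C.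

Step 2
Reactants: 2 4-formyl-2-methoxyphenyl pivalate; 3 methyl (E)-4-bromobut-2-enoate
Product: 4 methyl (E)-3-[3-(3-methoxy-4-pivaloyloxyphenyl)oxiran-2-yl]prop-2-enoate (racemic; cis/trans epoxide mixture used as such)
Conditions: LiN(SiMe3)2 added to 2 + 3, THF, −78 → −20 °C
Reagents that add atoms: none
Why: Vinylogous Darzens condensation: the bromo dienolate adds through its bromine-bearing carbon to the aldehyde and the alkoxide displaces bromide, the irreversible epoxide closure draining the reversible α-adduct. The epoxide geometry is irrelevant because both isomers open to the same ylide in step 3.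

Step 3
Reactants: 4 vinyl epoxide
Product: 5 methyl cis-2-(3-methoxy-4-pivaloyloxyphenyl)-2,3-dihydrofuran-3-carboxylate (racemic; 2S*,3R*)
Conditions: flash vacuum pyrolysis, 500 °C, 0.05 mbar, quartz tube, trap at −196 °C
Reagents that add atoms: none
Why: Thermal C–C cleavage of the epoxide to a carbonyl ylide and 6π (1,5-dipolar) electrocyclisation onto the acrylate; the disrotatory closure at short contact time should give the kinetic 2,3-cis isomer, and the gas phase excludes acid- or base-mediated epimerisation at C3.

Step 4
Reactants: 5 racemic cis ester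
Product: 6 racemic cis-4-[3-(hydroxymethyl)-2,3-dihydrofuran-2-yl]-2-methoxyphenol (2S*,3S*)
Conditions: LiAlH4 (excess), THF, −20 → 0 °C; aq. NH4Cl
Reagents that add atoms: none
Why: Hydride reduction of the ester is faster than enolisation at low temperature, so the cis relationship should be kept; the enol ether is inert and the loss of the aryl pivalate is accepted and repaired in step 5.

Step 5
Reactants: 6 racemic cis diol
Product: 7 racemic cis-[2-(3-methoxy-4-pivaloyloxyphenyl)-2,3-dihydrofuran-3-yl]methanol (2S*,3S*)
Conditions: PivCl (1.05 equiv), K2CO3, acetone, 0 °C → rt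
Reagents that add atoms: pivaloyl chloride, CC(C)(C)C(Cl)=O
Why: Chemoselective acylation of the phenoxide: carbonate deprotonates only the phenol, and a primary alcohol is not acylated by pivaloyl chloride without an amine catalyst; the basic medium is harmless to the enol ether.

Step 6
Reactants: 7 racemic cis alcohol
Product: 8 [(2S,3S)-2-(3-methoxy-4-pivaloyloxyphenyl)-2,3-dihydrofuran-3-yl]methanol
Conditions: Pseudomonas cepacia lipase (Amano PS, immobilised), vinyl acetate, t-BuOMe, 25 °C, stopped a little beyond half conversion
Reagents that add atoms: none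
Why: Lipase-catalysed kinetic resolution by irreversible transesterification with an enol ester; the enzyme should acylate the (2R,3R)-enantiomer and leave 8, whose two stereocentres were already fixed relative to each other in step 3. The hindered aryl pivalate is not a lipase substrate.

Step 7
Reactants: 2 4-formyl-2-methoxyphenyl pivalate
Product: 9 4-(hydroxymethyl)-2-methoxyphenyl pivalate
Conditions: NaBH4, THF–MeOH (10:1), 0 °C
Reagents that add atoms: none
Why: Borohydride reduction, chemoselective for the aldehyde over the hindered aryl ester at 0 °C and short reaction time.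

Step 8
Reactants: 9 4-(hydroxymethyl)-2-methoxyphenyl pivalate; 10 5-bromovanillin
Product: 11 3-bromo-5-methoxy-4-[(3-methoxy-4-pivaloyloxyphenyl)methoxy]benzaldehyde
Conditions: PPh3, DIAD, THF, 0 °C → rt
Reagents that add atoms: none
Why: Mitsunobu etherification: the acidic, formyl-activated phenol and a primary benzylic alcohol are ideal partners for SN2 displacement of the alkoxyphosphonium ion, and the neutral conditions spare the aryl pivalate and the aldehyde.

Step 9
Reactants: 11 aryl benzyl ether aldehyde
Product: 12 4-{[2-bromo-4-(dimethoxymethyl)-6-methoxyphenoxy]methyl}-2-methoxyphenyl pivalate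
Conditions: HC(OMe)3, p-TsOH·H2O (1 mol %), MeOH, rt; then Et3N
Reagents that add atoms: trimethyl orthoformate, COC(OC)OC; methanol (solvent, exchanges with it), CO
Why: Acid-catalysed acetalisation driven by the orthoformate as water scavenger; the dimethyl acetal protects the aldehyde from the zinc enolate of step 10 and is the electrophile precursor of step 13.

Step 10
Reactants: 12 aryl bromide acetal
Product: 13 methyl 2-{5-(dimethoxymethyl)-3-methoxy-2-[(3-methoxy-4-pivaloyloxyphenyl)methoxy]phenyl}acetate
Conditions: BrZnCH2CO2Me (from methyl bromoacetate and Zn dust, THF), Pd(dba)2 (2 mol %), P(t-Bu)3 (2 mol %), THF, 25 → 50 °C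
Reagents that add atoms: bromo(2-methoxy-2-oxoethyl)zinc (from methyl bromoacetate, COC(=O)CBr, and zinc), COC(=O)C[Zn]Br
Why: Palladium-catalysed α-arylation of an ester with a Reformatsky reagent (Negishi-type coupling): oxidative addition of the aryl bromide to zerovalent palladium, transmetalation of the zinc enolate and reductive elimination. The nearly neutral zinc enolate should leave the aryl pivalate and the acetal alone.

Step 11
Reactants: 13 arylacetate
Product: 14 methyl 2-diazo-2-{5-(dimethoxymethyl)-3-methoxy-2-[(3-methoxy-4-pivaloyloxyphenyl)methoxy]phenyl}acetate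
Conditions: 4-acetamidobenzenesulfonyl azide, DBU, MeCN, 0 °C → rt
Reagents that add atoms: 4-acetamidobenzenesulfonyl azide, CC(=O)Nc1ccc(cc1)S(=O)(=O)N=[N+]=[N-]
Why: Regitz diazo transfer to the benzylic ester enolate; arylacetates with an ortho benzyloxy group are standard substrates, and the amidine base does not attack the pivalate or the acetal.

Step 12
Reactants: 14 aryldiazoacetate
Product: 15 methyl (2S,3R)-5-(dimethoxymethyl)-7-methoxy-2-(3-methoxy-4-pivaloyloxyphenyl)-2,3-dihydrobenzofuran-3-carboxylate (2,3-cis)
Conditions: Rh2(R-PTTL)4 [dirhodium tetrakis(N-phthaloyl-(R)-tert-leucinate)] (1–2 mol %), toluene, −60 → −20 °C, slow addition of 14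
Reagents that add atoms: none
Why: Intramolecular 1,5 C–H insertion of a donor/acceptor rhodium carbenoid into the benzylic ether C–H bond; the concerted insertion should give the cis ring kinetically, and the chiral carboxylate ligands select the enantiotopic hydrogen and so set C2' and C3' together.

Step 13
Reactants: 8 [(2S,3S)-2-(3-methoxy-4-pivaloyloxyphenyl)-2,3-dihydrofuran-3-yl]methanol; 15 cis-dihydrobenzofuran ester dimethyl acetal
Product: 17 methyl (2S,3R)-7-methoxy-5-[(1S,2S,4S,5R,6S)-4-methoxy-2-(3-methoxy-4-pivaloyloxyphenyl)-3,7-dioxabicyclo[3.3.0]oct-6-yl]-2-(3-methoxy-4-pivaloyloxyphenyl)-2,3-dihydrobenzofuran-3-carboxylate (endo,endo furofuran 4-methyl acetal), via mixed methyl acetal 16 (not isolated)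
Conditions: Me3SiOTf (0.2 equiv), 4 Å MS, CH2Cl2, −78 → −40 °C; quench with aq. NaHCO3 at −78 °C
Reagents that add atoms: none
Why: Acetal exchange between the hydroxyl of 8 and 15 gives 16, which loses methoxide to form the aryl oxocarbenium ion O7=C6, stabilised by the para oxygen O1' of ring B. The enol ether carbon C5 attacks C6, and the ring oxocarbenium ion O3=C4 that results is capped by the liberated methanol. The closest known reaction type is the Lewis-acid-mediated cyclisation of 2-aryl-2,3-dihydrofuran-3-methanols with aryl aldehyde dimethyl acetals to 2,6-diaryl furofuran acetals, a Prins-type (Mukaiyama-like) addition of an enol ether to an oxocarbenium ion. The oxolane C1–C8–O7–C6–C5 closes in a 5-endo-trig sense at the C6=O7 bond and exo with respect to the enol ether double bond. C5 is controlled by the one-carbon tether from C1, which allows only the cis ring fusion; C1 and C2 come unchanged from 8, whose cis relationship places ring A on the concave face. C6 is expected to be set kinetically with ring B endo, as is usual for this class of closure, and C4 by attack of methanol on the convex face; C4 is removed in step 14. The step needs O-alkylation before C-alkylation and kinetic control at C6. These are secured by the free primary hydroxyl, which exchanges faster than the enol ether adds, and by low temperature, substoichiometric acid and a cold quench. The pivalate on ring A and the ester and pivalate around C2' disfavour ionisation at C2 and C2'.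

Step 14
Reactants: 17 furofuran 4-methyl acetal
Product: 18 methyl (2S,3R)-7-methoxy-2-(3-methoxy-4-pivaloyloxyphenyl)-5-[(1S,2S,5S,6S)-2-(3-methoxy-4-pivaloyloxyphenyl)-3,7-dioxabicyclo[3.3.0]oct-6-yl]-2,3-dihydrobenzofuran-3-carboxylate
Conditions: Et3SiH, BF3·OEt2, CH2Cl2, −78 → −40 °C
Reagents that add atoms: none
Why: Ionic hydrogenation of a cyclic acetal: BF3 ionises the C4–OMe bond to the ring oxocarbenium ion, which the silane reduces to CH2, so no stereocentre is at stake. The acetal ionises far more readily than the benzylic ethers, whose cleavage is further disfavoured at C2 and C2' by the acyl groups.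

Step 15
Reactants: 18 furofuran ester bis-pivalate
Product: 19 4-[(2S,3S)-3-(hydroxymethyl)-5-[(1S,2S,5S,6S)-2-(4-hydroxy-3-methoxyphenyl)-3,7-dioxabicyclo[3.3.0]oct-6-yl]-7-methoxy-2,3-dihydrobenzofuran-2-yl]-2-methoxyphenol (target)
Conditions: 18 added to LiAlH4 (excess), THF, −40 → 0 °C; aq. NH4Cl
Reagents that add atoms: none
Why: Global hydride reduction: the methyl ester becomes the C3' CH2OH and both aryl pivalates are cleaved to the phenols. Inverse addition at low temperature should make hydride addition outrun enolisation at C3', and the non-acidic medium leaves the endo,endo and cis centres untouched.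

## Compound list

1 | vanillin | COc1cc(C=O)ccc1O | starting material
2 | 4-formyl-2-methoxyphenyl pivalate | COc1cc(C=O)ccc1OC(=O)C(C)(C)C | intermediate
3 | methyl (E)-4-bromobut-2-enoate | COC(=O)/C=C/CBr | starting material
4 | methyl (E)-3-[3-(3-methoxy-4-pivaloyloxyphenyl)oxiran-2-yl]prop-2-enoate (racemic, epoxide cis/trans mixture) | COC(=O)/C=C/C1OC1c1ccc(OC(=O)C(C)(C)C)c(OC)c1 | intermediate
5 | methyl cis-2-(3-methoxy-4-pivaloyloxyphenyl)-2,3-dihydrofuran-3-carboxylate (racemic; relative configuration shown, 2S*,3R*) | COc1cc([C@H]2OC=C[C@H]2C(=O)OC)ccc1OC(=O)C(C)(C)C | intermediate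
6 | cis-4-[3-(hydroxymethyl)-2,3-dihydrofuran-2-yl]-2-methoxyphenol (racemic; relative configuration shown, 2S*,3S*) | COc1cc([C@H]2OC=C[C@H]2CO)ccc1O | intermediate
7 | cis-[2-(3-methoxy-4-pivaloyloxyphenyl)-2,3-dihydrofuran-3-yl]methanol (racemic; relative configuration shown, 2S*,3S*) | COc1cc([C@H]2OC=C[C@H]2CO)ccc1OC(=O)C(C)(C)C | intermediate
8 | [(2S,3S)-2-(3-methoxy-4-pivaloyloxyphenyl)-2,3-dihydrofuran-3-yl]methanol (single enantiomer) | COc1cc([C@H]2OC=C[C@H]2CO)ccc1OC(=O)C(C)(C)C | intermediate
9 | 4-(hydroxymethyl)-2-methoxyphenyl pivalate | COc1cc(CO)ccc1OC(=O)C(C)(C)C | intermediate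
10 | 5-bromovanillin | COc1cc(C=O)cc(Br)c1O | starting material
11 | 3-bromo-5-methoxy-4-[(3-methoxy-4-pivaloyloxyphenyl)methoxy]benzaldehyde | COc1cc(C=O)cc(Br)c1OCc1ccc(OC(=O)C(C)(C)C)c(OC)c1 | intermediate
12 | 4-{[2-bromo-4-(dimethoxymethyl)-6-methoxyphenoxy]methyl}-2-methoxyphenyl pivalate | COc1cc(C(OC)OC)cc(Br)c1OCc1ccc(OC(=O)C(C)(C)C)c(OC)c1 | intermediate
13 | methyl 2-{5-(dimethoxymethyl)-3-methoxy-2-[(3-methoxy-4-pivaloyloxyphenyl)methoxy]phenyl}acetate | COc1cc(C(OC)OC)cc(CC(=O)OC)c1OCc1ccc(OC(=O)C(C)(C)C)c(OC)c1 | intermediate
14 | methyl 2-diazo-2-{5-(dimethoxymethyl)-3-methoxy-2-[(3-methoxy-4-pivaloyloxyphenyl)methoxy]phenyl}acetate | COc1cc(C(OC)OC)cc(C(=[N+]=[N-])C(=O)OC)c1OCc1ccc(OC(=O)C(C)(C)C)c(OC)c1 | intermediate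
15 | methyl (2S,3R)-5-(dimethoxymethyl)-7-methoxy-2-(3-methoxy-4-pivaloyloxyphenyl)-2,3-dihydrobenzofuran-3-carboxylate (cis) | COC(OC)c1cc(OC)c2c(c1)[C@@H](C(=O)OC)[C@@H](c1ccc(OC(=O)C(C)(C)C)c(OC)c1)O2 | intermediate
16 | mixed methyl acetal of 15 with the hydroxyl of 8 (both epimers at the acetal carbon; not isolated) | COc1cc([C@H]2OC=C[C@H]2COC(OC)c2cc(OC)c3c(c2)[C@@H](C(=O)OC)[C@@H](c2ccc(OC(=O)C(C)(C)C)c(OC)c2)O3)ccc1OC(=O)C(C)(C)C | intermediate
17 | endo,endo furofuran 4-methyl acetal (1S,2S,4S,5R,6S; 2'S,3'R), ester bis-pivalate | COc1cc([C@H]2O[C@H](OC)[C@@H]3[C@H]2CO[C@@H]3c2cc(OC)c3c(c2)[C@@H](C(=O)OC)[C@@H](c2ccc(OC(=O)C(C)(C)C)c(OC)c2)O3)ccc1OC(=O)C(C)(C)C | intermediate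
18 | endo,endo furofuran (1S,2S,5S,6S; 2'S,3'R), ester bis-pivalate | COc1cc([C@H]2OC[C@@H]3[C@H]2CO[C@@H]3c2cc(OC)c3c(c2)[C@@H](C(=O)OC)[C@@H](c2ccc(OC(=O)C(C)(C)C)c(OC)c2)O3)ccc1OC(=O)C(C)(C)C | intermediate
19 | CNP0303197.1 (1S,2S,5S,6S; 2'S,3'S) | COc1cc([C@H]2OC[C@@H]3[C@H]2CO[C@@H]3c2cc(OC)c3c(c2)[C@@H](CO)[C@@H](c2ccc(O)c(OC)c2)O3)ccc1O | target

## Step count and least certain steps

Total: 15 steps. Longest linear sequence: 10 steps from vanillin (steps 1, 7, 8, 9, 10, 11, 12, 13, 14, 15); the dihydrofuran branch (steps 1–6) joins at step 13.

**Step 13 (key step).**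
- What may go wrong: triflic acid formed from Me3SiOTf and the free hydroxyl, together with the liberated methanol, may solvolyse the enol ether before acetal exchange is complete. Reversible ionisation at C6, which is para to O1' of ring B, may erode the kinetic endo selectivity.
- Fallback: set out from 8 and convert it with Me3SiCl and imidazole into its trimethylsilyl ether F1. Combine F1 with 15 and catalytic Me3SiOTf at −78 °C. This is an aprotic silyl-transfer acetal exchange in which methoxytrimethylsilane is the only by-product and also the capping nucleophile at C4. No protic acid or free methanol is present. The fallback returns to the route at 17.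

**Step 3.**
- What may go wrong: the epoxide 4 is heavier than the usual substrates of such pyrolyses and carries an aryl ester, so incomplete vaporisation or breakdown in the inlet is possible. Longer residence in the hot zone allows leakage from the cis to the trans dihydrofuran through reversible ring opening.
- Fallback: set out from 2 and build the ring by metathesis instead.
  - Allylboration of 2 with the (Z)-allylboronate 2-[(2Z)-4-(tert-butyldimethylsilyloxy)but-2-en-1-yl]-4,4,5,5-tetramethyl-1,3,2-dioxaborolane F2 (from (Z)-but-2-ene-1,4-diol) should give, through a chair transition state, the syn homoallylic alcohol 4-[(1S*,2S*)-2-(tert-butyldimethylsilyloxymethyl)-1-hydroxybut-3-en-1-yl]-2-methoxyphenyl pivalate F3.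
  - Transfer vinylation ([Ir(cod)Cl]2, Na2CO3, vinyl acetate, toluene, 100 °C) gives the vinyl ether F4.
  - Ring-closing metathesis with the second-generation Grubbs catalyst closes the cis-dihydrofuran silyl ether F5.
  - Bu4NF buffered with AcOH removes the silyl group, and the fallback returns to the route at 7.

**Step 6.**
- What may go wrong: poor discrimination between the enantiomers, because the stereocentre is one carbon away from the carbinol, or an acylation sense opposite to the one assumed.
- Fallback: set out from 6 and resolve through covalent diastereomers.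
  - Acylate both hydroxyls with (S)-2-methoxy-2-phenylacetic acid (carbodiimide, DMAP) and separate the diastereomeric diesters by crystallisation or chromatography.
  - The diester of the (2S,3S)-diol, F6, is methanolysed with K2CO3 in MeOH to the enantiopure diol (2S,3S)-4-[3-(hydroxymethyl)-2,3-dihydrofuran-2-yl]-2-methoxyphenol F7.
  - F7 is pivaloylated at the phenol under the conditions of step 5, and the fallback returns to the route at 8.

**Step 12.**
- What may go wrong: lower enantioselectivity than in the parent benzyloxyphenyl series, because the ether oxygen is flanked by the 7'-methoxy group and the O–CH2 bond is twisted in the insertion transition state; some trans isomer may also form.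
- Fallback: replace catalyst control by resolution through the coupling partner. Set out from 15 as obtained, containing its enantiomer methyl (2R,3S)-5-(dimethoxymethyl)-7-methoxy-2-(3-methoxy-4-pivaloyloxyphenyl)-2,3-dihydrobenzofuran-3-carboxylate F8, and use it in step 13 with enantiopure 8. F8 is then converted into the diastereomeric furofuran acetal F9, which differs from 17 in physical properties and is removed by chromatography or crystallisation. The fallback returns to the route at 17.

**Step 15.**
- What may go wrong: on the fully assembled compound, phenoxide formation and three acyl groups consume hydride, so enolisation at the benzylic, ester-bearing C3' may compete. This would give epimerisation or E1cB opening of the dihydrobenzofuran, and the epimer would be hard to remove at this stage.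
- Fallback: move the reduction to the fragment stage, where the product is small and separable. Set out from 15.
  - LiAlH4 at −40 °C gives the phenol–alcohol 4-[(2S,3S)-5-(dimethoxymethyl)-3-(hydroxymethyl)-7-methoxy-2,3-dihydrobenzofuran-2-yl]-2-methoxyphenol F10.
  - PivCl, pyridine and DMAP give the bis-pivalate acetal F11.
  - F11 and 8 under the conditions of step 13 give the tris-pivalate furofuran methyl acetal F12.
  - The conditions of step 14 give the tris-pivalate furofuran F13.
  - NaOMe in MeOH removes the three pivalates, and the fallback returns to the route at 19.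

## Further compounds

F1 | step 13 | [(2S,3S)-2-(3-methoxy-4-pivaloyloxyphenyl)-2,3-dihydrofuran-3-yl]methyl trimethylsilyl ether | COc1cc([C@H]2OC=C[C@H]2CO[Si](C)(C)C)ccc1OC(=O)C(C)(C)C
F2 | step 3 | 2-[(2Z)-4-(tert-butyldimethylsilyloxy)but-2-en-1-yl]-4,4,5,5-tetramethyl-1,3,2-dioxaborolane | CC(C)(C)[Si](C)(C)OC/C=C\CB1OC(C)(C)C(C)(C)O1
F3 | step 3 | 4-[(1S*,2S*)-2-(tert-butyldimethylsilyloxymethyl)-1-hydroxybut-3-en-1-yl]-2-methoxyphenyl pivalate (racemic, syn) | COc1cc([C@@H](O)[C@@H](C=C)CO[Si](C)(C)C(C)(C)C)ccc1OC(=O)C(C)(C)C
F4 | step 3 | 4-[(1S*,2S*)-2-(tert-butyldimethylsilyloxymethyl)-1-(vinyloxy)but-3-en-1-yl]-2-methoxyphenyl pivalate (racemic) | COc1cc([C@@H](OC=C)[C@@H](C=C)CO[Si](C)(C)C(C)(C)C)ccc1OC(=O)C(C)(C)C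
F5 | step 3 | cis-3-(tert-butyldimethylsilyloxymethyl)-2-(3-methoxy-4-pivaloyloxyphenyl)-2,3-dihydrofuran (racemic) | COc1cc([C@H]2OC=C[C@H]2CO[Si](C)(C)C(C)(C)C)ccc1OC(=O)C(C)(C)C
F6 | step 6 | bis[(S)-2-methoxy-2-phenylacetate] of (2S,3S)-4-[3-(hydroxymethyl)-2,3-dihydrofuran-2-yl]-2-methoxyphenol | COc1cc([C@H]2OC=C[C@H]2COC(=O)[C@@H](OC)c2ccccc2)ccc1OC(=O)[C@@H](OC)c1ccccc1
F7 | step 6 | (2S,3S)-4-[3-(hydroxymethyl)-2,3-dihydrofuran-2-yl]-2-methoxyphenol (single enantiomer) | COc1cc([C@H]2OC=C[C@H]2CO)ccc1O
F8 | step 12 | methyl (2R,3S)-5-(dimethoxymethyl)-7-methoxy-2-(3-methoxy-4-pivaloyloxyphenyl)-2,3-dihydrobenzofuran-3-carboxylate | COC(OC)c1cc(OC)c2c(c1)[C@H](C(=O)OC)[C@H](c1ccc(OC(=O)C(C)(C)C)c(OC)c1)O2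
F9 | step 12 | diastereomer of 17 with (2'R,3'S) dihydrobenzofuran | COc1cc([C@H]2O[C@H](OC)[C@@H]3[C@H]2CO[C@@H]3c2cc(OC)c3c(c2)[C@H](C(=O)OC)[C@H](c2ccc(OC(=O)C(C)(C)C)c(OC)c2)O3)ccc1OC(=O)C(C)(C)C
F10 | step 15 | 4-[(2S,3S)-5-(dimethoxymethyl)-3-(hydroxymethyl)-7-methoxy-2,3-dihydrobenzofuran-2-yl]-2-methoxyphenol | COC(OC)c1cc(OC)c2c(c1)[C@@H](CO)[C@@H](c1ccc(O)c(OC)c1)O2
F11 | step 15 | bis-pivalate of F10 (cis-dihydrobenzofuran-5-carbaldehyde dimethyl acetal) | COC(OC)c1cc(OC)c2c(c1)[C@@H](COC(=O)C(C)(C)C)[C@@H](c1ccc(OC(=O)C(C)(C)C)c(OC)c1)O2
F12 | step 15 | endo,endo furofuran 4-methyl acetal, tris-pivalate | COc1cc([C@H]2O[C@H](OC)[C@@H]3[C@H]2CO[C@@H]3c2cc(OC)c3c(c2)[C@@H](COC(=O)C(C)(C)C)[C@@H](c2ccc(OC(=O)C(C)(C)C)c(OC)c2)O3)ccc1OC(=O)C(C)(C)C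
F13 | step 15 | endo,endo furofuran, tris-pivalate | COc1cc([C@H]2OC[C@@H]3[C@H]2CO[C@@H]3c2cc(OC)c3c(c2)[C@@H](COC(=O)C(C)(C)C)[C@@H](c2ccc(OC(=O)C(C)(C)C)c(OC)c2)O3)ccc1OC(=O)C(C)(C)C
A1 | alternative 1 | trans,trans α-(aryl-hydroxymethyl)-β-(2-aryl-1,3-dithian-2-yl)-γ-menthyloxy butyrolactone | COc1cc([C@@H](O)[C@@H]2C(=O)O[C@H](O[C@H]3C[C@@H](C)CC[C@@H]3C(C)C)[C@H]2C2(c3cc(OC)c4c(c3)[C@@H](CO[Si](C)(C)C(C)(C)C)[C@@H](c3ccc(O[Si](C)(C)C(C)(C)C)c(OC)c3)O4)SCCCS2)ccc1O[Si](C)(C)C(C)(C)C
A2 | alternative 1 | (5S)-5-[(1S,2R,5S)-menthyloxy]furan-2(5H)-one | O=C1O[C@H](O[C@H]2C[C@@H](C)CC[C@@H]2C(C)C)C=C1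
A3 | alternative 1 | 2-aryl-1,3-dithiane of the silyl-protected cis-dihydrobenzofuran-5-carbaldehyde | C1(c2cc(OC)c3c(c2)[C@@H](CO[Si](C)(C)C(C)(C)C)[C@@H](c2ccc(O[Si](C)(C)C(C)(C)C)c(OC)c2)O3)SCCCS1
A4 | alternative 2 | methyl cis-2-aryl-2,3-dihydrobenzofuran-3-carboxylate carrying the furofuran (bis-silyl ether) | COc1cc([C@H]2OC[C@@H]3[C@H]2CO[C@@H]3c2cc(OC)c3c(c2)[C@@H](C(=O)OC)[C@@H](c2ccc(O[Si](C)(C)C(C)(C)C)c(OC)c2)O3)ccc1O[Si](C)(C)C(C)(C)C
A5 | alternative 2 | aryldiazoacetate carrying the furofuran and the ortho O-benzyl ether | COc1cc([C@H]2OC[C@@H]3[C@H]2CO[C@@H]3c2cc(OC)c(OCc3ccc(O[Si](C)(C)C(C)(C)C)c(OC)c3)c(C(=[N+]=[N-])C(=O)OC)c2)ccc1O[Si](C)(C)C(C)(C)C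
A6 | alternative 3 | cis-2-aryl-3-(silyloxymethyl)-7-methoxy-2,3-dihydrobenzofuran-5-ylmethyl pivalate | CC(C)(C)C(=O)OCc1cc(OC)c2c(c1)[C@@H](CO[Si](C)(C)C(C)(C)C)[C@@H](c1ccc(O[Si](C)(C)C(C)(C)C)c(OC)c1)O2
A7 | alternative 3 | 3-(1-aryl-2-(silyloxymethyl)but-3-ynyloxy)-4-methoxy-6-(pivaloyloxymethyl)-2-pyrone | C#C[C@@H](CO[Si](C)(C)C(C)(C)C)[C@@H](c1ccc(O[Si](C)(C)C(C)(C)C)c(OC)c1)Oc1c(OC)cc(COC(=O)C(C)(C)C)oc1=O
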